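**Plan**
- Retrosynthetic cuts: the C8–O angelate ester; C11=C13; the lactone C12–O bond; then both oxolane bonds C2–C3 and C1–C10 at once, leaving a cis-fused 3,10-oxirane on an eight-membered carbocycle plus a vinylboronate (C1–C2); then the oxirane oxygen, the C3=C10 unsaturation, C8–H, C7–C11, and the C6–C7/C8–C9 bonds (a ketene inserted into 3,5-dimethylcyclohexenone).
- Forward ring order: six-membered enone → eight-membered 1,3-dione (ketene [2+2], retro-aldol, two-carbon ring expansion) → oxirane → nine-membered oxacycle and oxolane in one operation (oxirane C–C cleavage to a carbonyl ylide, then [3+2]) → γ-lactone → angelate.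
- Enabling feature: the oxolane oxygen lies between C3, the γ-carbon of the C6 carbonyl through C4=C5 (a vinylogous α-carbon), and the methyl-bearing quaternary C10. Oxygen flanked by these two carbons is a push–pull carbonyl ylide, stored as the C3–C10 bond of an eight-membered 3,10-epoxy-4-en-6-one.
- Stereochemistry: C7 and C8 from transfer hydrogenation with dynamic kinetic resolution (cis, catalyst control); C3 and C10 from a reagent-controlled epoxidation, carried through conrotatory opening and suprafacial addition; C1 from the endo approach of the boronate (C–B to C–O with retention); C6 from hydride delivery anti to the C7 side chain.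

Key step: step 9

Remark on the chemistry: the stereodescriptors of the SMILES are taken literally, (1S,3S,6S,7R,8R,10R) in germacrane numbering (used for all C-locants below); the lactone is therefore cis-fused and the ring bonds C3–C4 and C10–C9 lie on opposite faces of the oxolane.

**Step 1**
Reactants: 1 3,5-dimethylcyclohex-2-en-1-one (racemic)
Product: 2 trimethyl[(3,5-dimethylcyclohexa-1,5-dien-1-yl)oxy]silane
Conditions: LiN(iPr)2, THF, −78 °C; Me3SiCl, −78 °C to rt
Reagents that add atoms: chlorotrimethylsilane, C[Si](C)(C)Cl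
Why: kinetic α'-deprotonation of the enone and O-silylation should give the cross-conjugated silyl dienol ether (silyl enol ether formation).

**Step 2**
Reactants: 2 trimethyl[(3,5-dimethylcyclohexa-1,5-dien-1-yl)oxy]silane; 3 trichloroacetyl chloride
Product: 4 7,7-dichloro-2,4-dimethyl-6-(trimethylsilyloxy)bicyclo[4.2.0]oct-4-en-8-one
Conditions: 3, Zn–Cu couple, Et2O, ultrasound, 15–20 °C
Reagents that add atoms: trichloroacetyl chloride (3, source of dichloroketene), ClC(=O)C(Cl)(Cl)Cl
Why: dichloroketene generated in the flask should add [2+2] to the electron-rich silyl enol ether double bond, its carbonyl carbon bonding to the unsubstituted enol carbon (ketene–enol ether cycloaddition).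

**Step 3**
Reactants: 4 7,7-dichloro-2,4-dimethyl-6-(trimethylsilyloxy)bicyclo[4.2.0]oct-4-en-8-one
Product: 6 5,7-dimethylcyclooct-4-ene-1,3-dione (racemate), via dechlorinated cyclobutanone 5 (not isolated)
Conditions: Zn dust, AcOH/H2O, 20 to 70 °C
Reagents that add atoms: none
Why: reductive dechlorination followed by desilylation should trigger strain-driven retro-aldol cleavage of the ring-fusion bond, the established two-carbon ring expansion to a cyclic 1,3-dione (C6 and C8 carbonyls, C7 between them).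

**Step 4**
Reactants: 6 5,7-dimethylcyclooct-4-ene-1,3-dione; 7 tert-butyl bromoacetate
Product: 8 tert-butyl 2-(4,6-dimethyl-2,8-dioxocyclooct-3-en-1-yl)acetate
Conditions: 7, K2CO3, Bu4NBr (cat.), PhMe/H2O, rt
Reagents that add atoms: tert-butyl bromoacetate (7), BrCC(=O)OC(C)(C)C
Why: C-alkylation of the 1,3-dione at the doubly activated C7 with a reactive α-halo ester (1,3-dicarbonyl alkylation); C7 stays labile and is fixed in step 5.

**Step 5**
Reactants: 8 tert-butyl 2-(4,6-dimethyl-2,8-dioxocyclooct-3-en-1-yl)acetate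
Product: 9 tert-butyl 2-[(1R,8R)-8-hydroxy-4,6-dimethyl-2-oxocyclooct-3-en-1-yl]acetate
Conditions: RuCl(p-cymene)[(R,R)-TsDPEN] (2 mol %), HCO2H/Et3N (5:2), CH2Cl2, 30 °C
Reagents that add atoms: none
Why: Noyori transfer hydrogenation with dynamic kinetic resolution: C7 epimerises through the enol, the non-conjugated C8 carbonyl is the more electrophilic, hydride adds anti to the C7 side chain (7,8-cis) and the ligand fixes the absolute sense (7R,8R).

**Step 6**
Reactants: 9 tert-butyl 2-[(1R,8R)-8-hydroxy-4,6-dimethyl-2-oxocyclooct-3-en-1-yl]acetate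
Product: 10 tert-butyl 2-[(1R,8R)-8-(tert-butyldimethylsilyloxy)-4,6-dimethyl-2-oxocyclooct-3-en-1-yl]acetate
Conditions: TBSOTf, 2,6-lutidine, CH2Cl2, −78 to 0 °C
Reagents that add atoms: tert-butyldimethylsilyl triflate, CC(C)(C)[Si](C)(C)OS(=O)(=O)C(F)(F)F
Why: silylation of the secondary alcohol under non-basic conditions avoids retro-aldol or β-elimination of the β-hydroxy ketone (silyl ether protection).

**Step 7**
Reactants: 10 tert-butyl 2-[(1R,8R)-8-(tert-butyldimethylsilyloxy)-4,6-dimethyl-2-oxocyclooct-3-en-1-yl]acetate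
Product: 11 tert-butyl 2-[(1R,3Z,5Z,8R)-8-(tert-butyldimethylsilyloxy)-4,6-dimethyl-2-oxocycloocta-3,5-dien-1-yl]acetate
Conditions: chloranil, t-BuOH, reflux
Reagents that add atoms: none
Why: quinone dehydrogenation of an enone through its dienol (hydride abstraction at the δ-carbon C10) should give the linear dienone, and both C10 epimers converge.

**Step 8**
Reactants: 11 tert-butyl 2-[(1R,3Z,5Z,8R)-8-(tert-butyldimethylsilyloxy)-4,6-dimethyl-2-oxocycloocta-3,5-dien-1-yl]acetate
Product: 12 tert-butyl 2-[(1R,3Z,5S,6R,8R)-8-(tert-butyldimethylsilyloxy)-5,6-epoxy-4,6-dimethyl-2-oxocyclooct-3-en-1-yl]acetate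
Conditions: L-fructose-derived Shi ketone (0.3 equiv), Oxone, K2CO3, Bu4NHSO4, MeCN/dimethoxymethane/aq. Na2B4O7 buffer, 0 °C
Reagents that add atoms: Oxone (potassium peroxymonosulfate), [K+].[O-]S(=O)(=O)OO
Why: Shi epoxidation: the dioxirane should take the electron-richer distal C3=C10 alkene of the dienone, and the spiro transition state of the chiral ketone sets the face, giving the cis-fused (3S,10R)-oxirane.

**Step 9**
Reactants: 12 tert-butyl 2-[(1R,3Z,5S,6R,8R)-8-(tert-butyldimethylsilyloxy)-5,6-epoxy-4,6-dimethyl-2-oxocyclooct-3-en-1-yl]acetate; 13 4,4,5,5-tetramethyl-2-vinyl-1,3,2-dioxaborolane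
Product: 15 tert-butyl 2-[(1S,3S,4Z,7R,8R,10R)-8-(tert-butyldimethylsilyloxy)-3,10-epoxy-4,10-dimethyl-6-oxo-1-(4,4,5,5-tetramethyl-1,3,2-dioxaborolan-2-yl)cyclodec-4-en-7-yl]acetate, via E,Z-carbonyl ylide 14 (not isolated)
Conditions: 13 (10 equiv), o-xylene, BHT (cat.), sealed tube, 150 °C
Reagents that add atoms: 4,4,5,5-tetramethyl-2-vinyl-1,3,2-dioxaborolane (13), C=CB1OC(C)(C)C(C)(C)O1
Why: Proposed new method: heat should break the C3–C10 bond of the oxirane in a thermal conrotatory four-electron electrocyclic opening, accessible because the resulting carbonyl ylide 14 is push–pull stabilised (C10 a dialkyl oxocarbenium carbon, C3 the γ-carbon of a dienolate reaching the C6 carbonyl through C4=C5), and 13 then captures the ylide in a concerted suprafacial [3+2] cycloaddition; the closest known reaction type is the thermal C–C opening of acyl- or aryl-substituted oxiranes (ring-fused epoxy ketones included) to carbonyl ylides followed by 1,3-dipolar cycloaddition to alkenes. Two rings are closed: the nine-membered oxacycle by ring expansion of the cyclooctene (the oxirane oxygen becomes a ring member as the C3–C10 bond is cleaved) and the oxolane by the intermolecular [3+2] across C3 and C10. C3 and C10 are controlled by the oxirane configuration, since conrotation turns C4 outward and C9 inward (the opposite sense would drive C4 against the C10 methyl), the C5–C8 chain keeps the face it held in the oxirane and 13 adds to the open face, which puts the C3–C4 and C10–C9 bonds on opposite faces of the oxolane (3S,10R); C1 is controlled by the endo approach that holds boron over the ylide oxygen and away from the inward C9 methylene, so boron ends cis to the C10 methyl. The step needs regioselectivity, secured by polarity matching (nucleophilic C3 bonds to the unsubstituted vinyl carbon, the α-boryl carbon closes on electrophilic C10), and it needs capture to outrun rotation about the ylide C–O bonds, secured by the large excess of 13. 1,5-Electrocyclisation to a dihydrofuran is shut off because C4 is anti to C10 in this ylide.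

**Step 10**
Reactants: 15 boronate cycloadduct
Product: 16 tert-butyl 2-[(1S,3S,4Z,7R,8R,10R)-8-(tert-butyldimethylsilyloxy)-3,10-epoxy-1-hydroxy-4,10-dimethyl-6-oxocyclodec-4-en-7-yl]acetate
Conditions: NaBO3·4H2O, THF/H2O (1:1), rt
Reagents that add atoms: sodium perborate, [Na+].[O-]OB=O
Why: oxidation of the secondary alkylboronate by 1,2-migration of carbon from boron to oxygen should give the C1 alcohol with retention (1S); the β,β-disubstituted enone is left alone by this mild oxidant.

**Step 11**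
Reactants: 16 C1 alcohol
Product: 18 (1S,3S,4Z,6S,7S,8R,10R)-8-(tert-butyldimethylsilyloxy)-3,10-epoxy-1-hydroxy-13-norgermacr-4-en-12,6-olide, via hydroxy ester 17 (not isolated)
Conditions: NaBH4, CeCl3·7H2O, MeOH, −40 °C; then p-TsOH·H2O (cat.), PhMe, 50 °C
Reagents that add atoms: none
Why: Luche reduction should give 1,2-reduction of the enone, hydride entering C6 anti to the C7 side chain so that the new hydroxyl is cis to it (6S) and closes the cis-fused γ-lactone by acid-catalysed transesterification.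

**Step 12**
Reactants: 18 cis-fused lactone
Product: 21 (1S,3S,4Z,6S,7S,8R,10R)-8-(tert-butyldimethylsilyloxy)-3,10-epoxy-1-hydroxygermacra-4,11(13)-dien-12,6-olide, via Mannich base 19 (not isolated), via trimethylammonium iodide 20 (not isolated)
Conditions: LiN(iPr)2 (2.5 equiv), THF, −78 °C; CH2=NMe2+ I− (Eschenmoser's salt), −78 °C to rt; then MeI, MeOH, rt; then aq. NaHCO3, CH2Cl2
Reagents that add atoms: Eschenmoser's salt, C=[N+](C)C.[I-]
Why: aminomethylation of the lactone enolate, N-methylation and E1cB loss of trimethylamine is the standard route to α-methylene-γ-lactones; no stereocenter is touched (the 7S label in 17–21 is only a priority change caused by silicon).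

**Step 13**
Reactants: 21 α-methylene lactone silyl ether
Product: 22 (1S,3S,4Z,6S,7R,8R,10R)-3,10-epoxy-1,8-dihydroxygermacra-4,11(13)-dien-12,6-olide
Conditions: HF·pyridine, THF/pyridine, 0 °C to rt
Reagents that add atoms: none
Why: buffered fluoride desilylation should free the C8 hydroxyl without conjugate addition to the methylene lactone.

**Step 14**
Reactants: 22 diol; 23 angelic acid
Product: 24 (1S,3S,4Z,6S,7R,8R,10R)-8-angeloyloxy-3,10-epoxy-1-hydroxygermacra-4,11(13)-dien-12,6-olide (target)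
Conditions: 23, 2,4,6-trichlorobenzoyl chloride, Et3N, PhMe, rt; then 22 (1.0 equiv), 70 °C
Reagents that add atoms: angelic acid (23), C/C=C(/C)C(=O)O
Why: Yamaguchi esterification through the preformed mixed anhydride keeps the Z geometry of the angelate, and the C8 hydroxyl should react in preference to the C1 hydroxyl, which is neopentylic (next to the fully substituted C10).

**Compound list**
1 | 3,5-dimethylcyclohex-2-en-1-one (racemic) | CC1=CC(=O)CC(C)C1 | starting material
2 | trimethyl[(3,5-dimethylcyclohexa-1,5-dien-1-yl)oxy]silane (racemic) | C[Si](C)(C)OC1=CC(C)CC(C)=C1 | intermediate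
3 | trichloroacetyl chloride | ClC(=O)C(Cl)(Cl)Cl | starting material
4 | 7,7-dichloro-2,4-dimethyl-6-(trimethylsilyloxy)bicyclo[4.2.0]oct-4-en-8-one (racemic, cis-fused, both C2 epimers) | C[Si](C)(C)OC12C=C(C)CC(C)C1C(=O)C2(Cl)Cl | intermediate
5 | 2,4-dimethyl-6-(trimethylsilyloxy)bicyclo[4.2.0]oct-4-en-8-one (racemic) | C[Si](C)(C)OC12C=C(C)CC(C)C1C(=O)C2 | intermediate (not isolated)
6 | (4Z)-5,7-dimethylcyclooct-4-ene-1,3-dione (racemic) | O=C1/C=C(/C)CC(C)CC(=O)C1 | intermediate
7 | tert-butyl bromoacetate | BrCC(=O)OC(C)(C)C | starting material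
8 | tert-butyl 2-(4,6-dimethyl-2,8-dioxocyclooct-3-en-1-yl)acetate (stereoisomer mixture, C1 labile) | O=C1/C=C(/C)CC(C)CC(=O)C1CC(=O)OC(C)(C)C | intermediate
9 | tert-butyl 2-[(1R,8R)-8-hydroxy-4,6-dimethyl-2-oxocyclooct-3-en-1-yl]acetate (1,8-cis, both C6 epimers) | O=C1/C=C(/C)CC(C)C[C@@H](O)[C@H]1CC(=O)OC(C)(C)C | intermediate
10 | tert-butyl 2-[(1R,8R)-8-(tert-butyldimethylsilyloxy)-4,6-dimethyl-2-oxocyclooct-3-en-1-yl]acetate (both C6 epimers) | O=C1/C=C(/C)CC(C)C[C@@H](O[Si](C)(C)C(C)(C)C)[C@H]1CC(=O)OC(C)(C)C | intermediate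
11 | tert-butyl 2-[(1R,3Z,5Z,8R)-8-(tert-butyldimethylsilyloxy)-4,6-dimethyl-2-oxocycloocta-3,5-dien-1-yl]acetate | O=C1/C=C(/C)\C=C(\C)C[C@@H](O[Si](C)(C)C(C)(C)C)[C@H]1CC(=O)OC(C)(C)C | intermediate
12 | tert-butyl 2-[(1R,3Z,5S,6R,8R)-8-(tert-butyldimethylsilyloxy)-5,6-epoxy-4,6-dimethyl-2-oxocyclooct-3-en-1-yl]acetate (cis-fused oxirane; its C5 and C6 are C3 and C10 of the target) | O=C1/C=C(/C)[C@@H]2O[C@]2(C)C[C@@H](O[Si](C)(C)C(C)(C)C)[C@H]1CC(=O)OC(C)(C)C | intermediate
13 | 4,4,5,5-tetramethyl-2-vinyl-1,3,2-dioxaborolane (vinylboronic acid pinacol ester) | C=CB1OC(C)(C)C(C)(C)O1 | starting material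
14 | nine-membered cyclic carbonyl ylide from 12, C3(−)–O(+)=C10, C4 anti to C10 and C9 syn to C3 (E,Z) | O=C1/C=C(/C)[CH-]/[O+]=C(/C)C[C@@H](O[Si](C)(C)C(C)(C)C)[C@H]1CC(=O)OC(C)(C)C | intermediate (not isolated)
15 | tert-butyl 2-[(1S,3S,4Z,7R,8R,10R)-8-(tert-butyldimethylsilyloxy)-3,10-epoxy-4,10-dimethyl-6-oxo-1-(4,4,5,5-tetramethyl-1,3,2-dioxaborolan-2-yl)cyclodec-4-en-7-yl]acetate | O=C1/C=C(/C)[C@@H]2C[C@H](B3OC(C)(C)C(C)(C)O3)[C@@](C)(C[C@@H](O[Si](C)(C)C(C)(C)C)[C@H]1CC(=O)OC(C)(C)C)O2 | intermediate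
16 | tert-butyl 2-[(1S,3S,4Z,7R,8R,10R)-8-(tert-butyldimethylsilyloxy)-3,10-epoxy-1-hydroxy-4,10-dimethyl-6-oxocyclodec-4-en-7-yl]acetate | O=C1/C=C(/C)[C@@H]2C[C@H](O)[C@@](C)(C[C@@H](O[Si](C)(C)C(C)(C)C)[C@H]1CC(=O)OC(C)(C)C)O2 | intermediate
17 | tert-butyl 2-[(1S,3S,4Z,6S,7S,8R,10R)-8-(tert-butyldimethylsilyloxy)-3,10-epoxy-1,6-dihydroxy-4,10-dimethylcyclodec-4-en-7-yl]acetate | O[C@H]1/C=C(/C)[C@@H]2C[C@H](O)[C@@](C)(C[C@@H](O[Si](C)(C)C(C)(C)C)[C@H]1CC(=O)OC(C)(C)C)O2 | intermediate (not isolated)
18 | (1S,3S,4Z,6S,7S,8R,10R)-8-(tert-butyldimethylsilyloxy)-3,10-epoxy-1-hydroxy-13-norgermacr-4-en-12,6-olide (cis-fused lactone) | C1C(=O)O[C@H]2/C=C(/C)[C@@H]3C[C@H](O)[C@@](C)(C[C@@H](O[Si](C)(C)C(C)(C)C)[C@@H]12)O3 | intermediate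
19 | 13-(dimethylamino) derivative of 18, (1S,3S,4Z,6S,7S,8R,10R)-8-(tert-butyldimethylsilyloxy)-13-(dimethylamino)-3,10-epoxy-1-hydroxygermacr-4-en-12,6-olide (C11 epimers) | CN(C)CC1C(=O)O[C@H]2/C=C(/C)[C@@H]3C[C@H](O)[C@@](C)(C[C@@H](O[Si](C)(C)C(C)(C)C)[C@@H]12)O3 | intermediate (not isolated)
20 | N-methyl quaternary ammonium iodide of 19 (C11 epimers) | C[N+](C)(C)CC1C(=O)O[C@H]2/C=C(/C)[C@@H]3C[C@H](O)[C@@](C)(C[C@@H](O[Si](C)(C)C(C)(C)C)[C@@H]12)O3.[I-] | intermediate (not isolated)
21 | (1S,3S,4Z,6S,7S,8R,10R)-8-(tert-butyldimethylsilyloxy)-3,10-epoxy-1-hydroxygermacra-4,11(13)-dien-12,6-olide | C=C1C(=O)O[C@H]2/C=C(/C)[C@@H]3C[C@H](O)[C@@](C)(C[C@@H](O[Si](C)(C)C(C)(C)C)[C@@H]12)O3 | intermediate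
22 | (1S,3S,4Z,6S,7R,8R,10R)-3,10-epoxy-1,8-dihydroxygermacra-4,11(13)-dien-12,6-olide | C=C1C(=O)O[C@H]2/C=C(/C)[C@@H]3C[C@H](O)[C@@](C)(C[C@@H](O)[C@@H]12)O3 | intermediate
23 | angelic acid, (Z)-2-methylbut-2-enoic acid | C/C=C(/C)C(=O)O | starting material
24 | (1S,3S,4Z,6S,7R,8R,10R)-8-angeloyloxy-3,10-epoxy-1-hydroxygermacra-4,11(13)-dien-12,6-olide | C=C1C(=O)O[C@H]2/C=C(/C)[C@@H]3C[C@H](O)[C@@](C)(C[C@@H](OC(=O)/C(C)=C\C)[C@@H]12)O3 | target

**Totals**
Total step count: 14. Longest linear sequence: 14 steps (1 to 24).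

**Three steps most likely to fail**

1. Step 9. The E,Z ylide is strained and may relax by rotation about its C–O bonds to the all-cis ylide, or re-close, before it is intercepted; that would erode or reverse the relationship between C3 and C10. A 1,4-hydrogen shift from C9 or the C10 methyl to C3 would drain the ylide, and traces of acid would open the C10–O bond heterolytically instead.

2. Step 5. Epimerisation at C7 may be slow relative to reduction (poor dynamic resolution), and the conjugated C6 carbonyl or the C4=C5 bond may be reduced as well. The fallback sets out from 8 and comes back at 9.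
   - NaBH4 in MeOH/CH2Cl2 at −78 °C should reduce the C8 carbonyl anti to the C7 side chain, giving the racemic cis-hydroxy ketone, that is 9 together with its enantiomer F1.
   - Candida antarctica lipase B with vinyl acetate should acetylate the 8R alcohol to the acetate F2 and leave F1.
   - After separation, the same lipase in pH 7 buffer should deacetylate F2 to 9 without base-induced elimination.

3. Step 14. Site selectivity may be lost (acylation of the C1 hydroxyl as well), and the angelate may isomerise from Z to E on prolonged heating. The fallback sets out from 21 and comes back at 24.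
   - 4-Methoxybenzyl trichloroacetimidate with La(OTf)3 (cat.) should protect the C1 hydroxyl of 21, giving the PMB ether F3.
   - HF·pyridine should free the C8 hydroxyl, giving F4.
   - Yamaguchi esterification with 23 should give the angelate F5.
   - DDQ in CH2Cl2/pH 7 buffer should remove the PMB group and deliver 24.

**Further compounds**
F1 | step 5 | tert-butyl 2-[(1S,8S)-8-hydroxy-4,6-dimethyl-2-oxocyclooct-3-en-1-yl]acetate (enantiomer of 9) | O=C1/C=C(/C)CC(C)C[C@H](O)[C@@H]1CC(=O)OC(C)(C)C
F2 | step 5 | tert-butyl 2-[(1R,8R)-8-acetoxy-4,6-dimethyl-2-oxocyclooct-3-en-1-yl]acetate | O=C1/C=C(/C)CC(C)C[C@@H](OC(C)=O)[C@H]1CC(=O)OC(C)(C)C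
F3 | step 14 | (1S,3S,4Z,6S,7S,8R,10R)-8-(tert-butyldimethylsilyloxy)-3,10-epoxy-1-(4-methoxybenzyloxy)germacra-4,11(13)-dien-12,6-olide | C=C1C(=O)O[C@H]2/C=C(/C)[C@@H]3C[C@H](OCc4ccc(OC)cc4)[C@@](C)(C[C@@H](O[Si](C)(C)C(C)(C)C)[C@@H]12)O3
F4 | step 14 | (1S,3S,4Z,6S,7R,8R,10R)-3,10-epoxy-8-hydroxy-1-(4-methoxybenzyloxy)germacra-4,11(13)-dien-12,6-olide | C=C1C(=O)O[C@H]2/C=C(/C)[C@@H]3C[C@H](OCc4ccc(OC)cc4)[C@@](C)(C[C@@H](O)[C@@H]12)O3
F5 | step 14 | (1S,3S,4Z,6S,7R,8R,10R)-8-angeloyloxy-3,10-epoxy-1-(4-methoxybenzyloxy)germacra-4,11(13)-dien-12,6-olide | C=C1C(=O)O[C@H]2/C=C(/C)[C@@H]3C[C@H](OCc4ccc(OC)cc4)[C@@](C)(C[C@@H](OC(=O)/C(C)=C\C)[C@@H]12)O3
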